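**Retrosynthetic overview**

1. Target 8 ⇐ β-keto acetal 7 (acid closes O1–C2, MOM falls in the same pot) ⇐ 2'-hydroxychalcone 6 by Tl(III) oxidative 1,2-aryl shift. The C3–aryl bond is made by migration, not by the usual deoxybenzoin/C1-insertion or 3-halochromone Suzuki route.
2. Chalcone 6 ⇐ Claisen–Schmidt condensation of ketone 4 with 2,4,5-trimethoxybenzaldehyde 5.
3. Ketone 4 ⇐ selective MOM ether of hydroquinone 3 ⇐ Elbs para C–H hydroxylation of paeonol 1.
4. Ring order: both benzene rings are bought intact; the pyran-4-one ring is the only ring formed, in the last step.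

Assumption: the target is achiral (no stereocentre), so there is no enantiomer to select; the only stereo-elements on the way are the E-alkene of 6 and a transient racemic centre in 7 that becomes sp2.

**Route**

Step 1
Reactants: 1 paeonol (1-(2-hydroxy-4-methoxyphenyl)ethanone)
Product: 3 1-(2,5-dihydroxy-4-methoxyphenyl)ethanone, via aryl potassium sulfate 2 (not isolated)
Conditions: K2S2O8 (1.1 equiv), 10% aq KOH, 10–20 °C, 24 h; acidify, Et2O wash (recovers 1); then conc. HCl, 90 °C, 30 min
Reagents that add atoms: potassium peroxodisulfate, [K+].[K+].[O-]S(=O)(=O)OOS(=O)(=O)[O-]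
Why: Elbs persulfate oxidation, in which the phenoxide attacks the peroxide oxygen through its free para carbon (C5) to give aryl sulfate 2, which acid hydrolyses by S–O cleavage to the hydroquinone; conversion is modest (about 30–45%) but unreacted 1 is recycled, and no stereocentre is formed.

Step 2
Reactants: 3 1-(2,5-dihydroxy-4-methoxyphenyl)ethanone
Product: 4 1-[2-hydroxy-4-methoxy-5-(methoxymethoxy)phenyl]ethanone
Conditions: MOMCl (1.1 equiv), i-Pr2NEt (1.5 equiv), CH2Cl2, 0 °C to rt, N2
Reagents that add atoms: chloromethyl methyl ether, COCCl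
Why: O-alkylation (MOM ether formation) is selective for the 5-OH because the 2-OH is held in a strong hydrogen bond to the ketone and is far less nucleophilic under amine-base conditions.

Step 3
Reactants: 4 1-[2-hydroxy-4-methoxy-5-(methoxymethoxy)phenyl]ethanone; 5 2,4,5-trimethoxybenzaldehyde
Product: 6 (E)-1-[2-hydroxy-4-methoxy-5-(methoxymethoxy)phenyl]-3-(2,4,5-trimethoxyphenyl)prop-2-en-1-one
Conditions: 50% aq KOH (10 equiv), EtOH, rt, 48 h; then cold dilute AcOH to pH 5–6
Reagents that add atoms: none
Why: Claisen–Schmidt condensation (aldol addition of the methyl ketone enolate to the non-enolisable aldehyde, then E1cB dehydration) gives the thermodynamic E-enone, and the MOM ether is stable to base and to the mild acid quench.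

Step 4
Reactants: 6 (E)-1-[2-hydroxy-4-methoxy-5-(methoxymethoxy)phenyl]-3-(2,4,5-trimethoxyphenyl)prop-2-en-1-one
Product: 8 6-hydroxy-7-methoxy-3-(2,4,5-trimethoxyphenyl)-4H-chromen-4-one, via dimethyl acetal 7 (not isolated)
Conditions: Tl(NO3)3·3H2O (1.1 equiv), MeOH/HC(OMe)3 3:1, 0 °C to rt, 2 h; filter off TlNO3; then 10% aq HCl, 60 °C, 3 h
Reagents that add atoms: methanol, CO (supplies the two acetal OMe groups of 7; none of its atoms remain in 8)
Why: Tl(III) oxythallates the enone (Tl on Cα, MeOH on Cβ) and loss of Tl(I) drives a 1,2-shift of the electron-rich trimethoxyphenyl group from Cβ to Cα (oxidative rearrangement of a 2'-hydroxychalcone, the laboratory analogue of isoflavone synthase) to give acetal 7, which under acid cyclises through the chelated phenol with loss of two MeOH while the MOM acetal is hydrolysed; the racemic centre of 7 becomes sp2, so no stereochemistry is at stake.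

**Compound list**

1 | paeonol, 1-(2-hydroxy-4-methoxyphenyl)ethanone | CC(=O)c1ccc(OC)cc1O | starting material
2 | potassium 5-acetyl-4-hydroxy-2-methoxyphenyl sulfate | CC(=O)c1cc(OS(=O)(=O)[O-])c(OC)cc1O.[K+] | intermediate (not isolated)
3 | 1-(2,5-dihydroxy-4-methoxyphenyl)ethanone | CC(=O)c1cc(O)c(OC)cc1O | intermediate
4 | 1-[2-hydroxy-4-methoxy-5-(methoxymethoxy)phenyl]ethanone | CC(=O)c1cc(OCOC)c(OC)cc1O | intermediate
5 | 2,4,5-trimethoxybenzaldehyde | COc1cc(OC)c(C=O)cc1OC | starting material
6 | (E)-1-[2-hydroxy-4-methoxy-5-(methoxymethoxy)phenyl]-3-(2,4,5-trimethoxyphenyl)prop-2-en-1-one | COCOc1cc(C(=O)/C=C/c2cc(OC)c(OC)cc2OC)c(O)cc1OC | intermediate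
7 | 1-[2-hydroxy-4-methoxy-5-(methoxymethoxy)phenyl]-3,3-dimethoxy-2-(2,4,5-trimethoxyphenyl)propan-1-one (racemic) | COCOc1cc(C(=O)C(C(OC)OC)c2cc(OC)c(OC)cc2OC)c(O)cc1OC | intermediate (not isolated)
8 | 6-hydroxy-7-methoxy-3-(2,4,5-trimethoxyphenyl)-4H-chromen-4-one | COc1cc2occ(-c3cc(OC)c(OC)cc3OC)c(=O)c2cc1O | target

**Step count and risks**

Total step count: 4. Longest linear sequence: 4 steps (1 → 3 → 4 → 6 → 8); aldehyde 5 is bought.

Three steps most likely to fail:

Step 4 (oxidative aryl migration). The risks are early loss of the MOM group in the acidic methanol followed by Tl(III) oxidation of the freed hydroquinone, aurone formation, and oxidation of the trimethoxyphenyl ring; thallium salts are also highly toxic and need contained handling. The fallback gives up the rearrangement and makes the C3–aryl bond by cross-coupling. It sets out from 4 and comes back to the route at 8. Ketone 4 is heated with N,N-dimethylformamide dimethyl acetal (toluene, 90 °C) to give the enaminone (E)-3-(dimethylamino)-1-[2-hydroxy-4-methoxy-5-(methoxymethoxy)phenyl]prop-2-en-1-one F1. Iodine and pyridine in CHCl3 at rt cyclise it, with loss of dimethylamine, to 3-iodo-7-methoxy-6-(methoxymethoxy)-4H-chromen-4-one F2. Suzuki–Miyaura coupling with commercial 2,4,5-trimethoxyphenylboronic acid (Pd(dppf)Cl2, K2CO3, dioxane/H2O, 80 °C) gives 7-methoxy-6-(methoxymethoxy)-3-(2,4,5-trimethoxyphenyl)-4H-chromen-4-one F3. 10% HCl in MeOH at 50 °C then removes the MOM group and gives 8.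

Step 3 (Claisen–Schmidt condensation). The free 2-OH is deprotonated first, so the enolate must form from a phenoxide, and the aldehyde is electron-rich and ortho-substituted; the condensation may stall or drift to the flavanone. The fallback masks the chelated phenol as well. It sets out from 4 and comes back to the route at 8. Ketone 4 with NaH and MOMCl in DMF (0 °C to rt) gives 1-[4-methoxy-2,5-bis(methoxymethoxy)phenyl]ethanone F4. This condenses readily with 5 (KOH, EtOH, rt) to (E)-1-[4-methoxy-2,5-bis(methoxymethoxy)phenyl]-3-(2,4,5-trimethoxyphenyl)prop-2-en-1-one F5. Under the conditions of step 4, Tl(NO3)3 in MeOH/HC(OMe)3 gives 3,3-dimethoxy-1-[4-methoxy-2,5-bis(methoxymethoxy)phenyl]-2-(2,4,5-trimethoxyphenyl)propan-1-one F6, and hot aqueous HCl removes both MOM groups and cyclises to 8.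

Step 1 (Elbs oxidation). Conversion is inherently low and the hydroquinone can over-oxidise, so material throughput may be poor. The fallback replaces the direct C–H hydroxylation by halogenation and catalytic C–O coupling. It sets out from 1 and comes back to the route at 3. Paeonol 1 is brominated para to the phenol (NBS, MeCN, 0 °C to rt) to 1-(5-bromo-2-hydroxy-4-methoxyphenyl)ethanone F7. Copper-catalysed hydroxylation of the aryl bromide (CuI, an oxalamide ligand, KOH, DMSO/H2O, 100 °C, then acidification) gives 3.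

**Further compounds**

F1 | step 4 | (E)-3-(dimethylamino)-1-[2-hydroxy-4-methoxy-5-(methoxymethoxy)phenyl]prop-2-en-1-one | CN(C)/C=C/C(=O)c1cc(OCOC)c(OC)cc1O
F2 | step 4 | 3-iodo-7-methoxy-6-(methoxymethoxy)-4H-chromen-4-one | COCOc1cc2c(=O)c(I)coc2cc1OC
F3 | step 4 | 7-methoxy-6-(methoxymethoxy)-3-(2,4,5-trimethoxyphenyl)-4H-chromen-4-one | COCOc1cc2c(=O)c(-c3cc(OC)c(OC)cc3OC)coc2cc1OC
F4 | step 3 | 1-[4-methoxy-2,5-bis(methoxymethoxy)phenyl]ethanone | CC(=O)c1cc(OCOC)c(OC)cc1OCOC
F5 | step 3 | (E)-1-[4-methoxy-2,5-bis(methoxymethoxy)phenyl]-3-(2,4,5-trimethoxyphenyl)prop-2-en-1-one | COCOc1cc(C(=O)/C=C/c2cc(OC)c(OC)cc2OC)c(OCOC)cc1OC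
F6 | step 3 | 3,3-dimethoxy-1-[4-methoxy-2,5-bis(methoxymethoxy)phenyl]-2-(2,4,5-trimethoxyphenyl)propan-1-one | COCOc1cc(C(=O)C(C(OC)OC)c2cc(OC)c(OC)cc2OC)c(OCOC)cc1OC
F7 | step 1 | 1-(5-bromo-2-hydroxy-4-methoxyphenyl)ethanone | CC(=O)c1cc(Br)c(OC)cc1O
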